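**Retrosynthetic overview**
1. Last bond: the C3–O ester to angelic acid, made on the free cis-(2R,3R) alcohol 16.
2. The isopropenyl group comes from dehydration of a C2–CMe2OH group; the acetyl group comes from the aryl bromide by Stille coupling, run while the C2–O bond is not yet allylic.
3. Only one ring is formed, the dihydrofuran: the ortho-phenoxide opens an erythro trisubstituted epoxide 5-exo, with inversion at C2, which gives the 2,3-cis relationship. The benzene ring is bought.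
4. The epoxide comes from a syn-(2S,3R) α-chloro-β-hydroxy ester (silylation, two MeMgBr, base). Both stereocentres come from a ketoreductase dynamic kinetic reduction of the racemising α-chloro-β-keto ester.
5. The keto ester comes from 2'-hydroxy-3',4'-dimethoxyacetophenone by bromination para to OH, O-allylation, Claisen condensation with diethyl carbonate and chlorination.

Assumption: 1 and angelic acid are bought; the ketoreductase is the panel enzyme found by screening for the (2S,3R) product (target >98% ee, syn:anti >20:1).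

Step 1
Reactants: 1 1-(2-hydroxy-3,4-dimethoxyphenyl)ethan-1-one
Product: 2 1-(5-bromo-2-hydroxy-3,4-dimethoxyphenyl)ethan-1-one
Conditions: NBS (1.05 equiv), MeCN, 0 °C to rt
Reagents that add atoms: N-bromosuccinimide O=C1CCC(=O)N1Br
Why: Electrophilic aromatic bromination goes para to the free phenol (and ortho to the 4-OMe), the only strongly activated open ring position.

Step 2
Reactants: 2 1-(5-bromo-2-hydroxy-3,4-dimethoxyphenyl)ethan-1-one
Product: 3 1-[5-bromo-3,4-dimethoxy-2-(prop-2-en-1-yloxy)phenyl]ethan-1-one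
Conditions: allyl bromide (1.5 equiv), K2CO3 (2 equiv), DMF, 60 °C
Reagents that add atoms: allyl bromide C=CCBr
Why: Williamson etherification masks the phenol as an allyl ether that survives base, Grignard reagent and enzyme and is later removed under neutral conditions.

Step 3
Reactants: 3 1-[5-bromo-3,4-dimethoxy-2-(prop-2-en-1-yloxy)phenyl]ethan-1-one
Product: 4 ethyl 3-[5-bromo-3,4-dimethoxy-2-(prop-2-en-1-yloxy)phenyl]-3-oxopropanoate
Conditions: NaH (3 equiv), (EtO)2CO (5 equiv), THF, reflux; then 1 M HCl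
Reagents that add atoms: diethyl carbonate CCOC(=O)OCC
Why: Crossed Claisen condensation of the methyl ketone enolate with non-enolisable diethyl carbonate is driven to completion by deprotonation of the β-keto ester.

Step 4
Reactants: 4 ethyl 3-[5-bromo-3,4-dimethoxy-2-(prop-2-en-1-yloxy)phenyl]-3-oxopropanoate
Product: 5 ethyl 3-[5-bromo-3,4-dimethoxy-2-(prop-2-en-1-yloxy)phenyl]-2-chloro-3-oxopropanoate (racemic)
Conditions: NCS (1.05 equiv), Mg(ClO4)2 (10 mol %), MeCN, rt
Reagents that add atoms: N-chlorosuccinimide O=C1CCC(=O)N1Cl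
Why: Lewis-acid-promoted electrophilic α-chlorination of the enolised β-keto ester is selective for the doubly activated carbon and leaves the allyl group and the deactivated ring alone.

Step 5
Reactants: 5 ethyl 3-[5-bromo-3,4-dimethoxy-2-(prop-2-en-1-yloxy)phenyl]-2-chloro-3-oxopropanoate (racemic)
Product: 6 ethyl (2S,3R)-3-[5-bromo-3,4-dimethoxy-2-(prop-2-en-1-yloxy)phenyl]-2-chloro-3-hydroxypropanoate
Conditions: ketoreductase (KRED, NADPH-dependent, EC 1.1.1), NADP+ (cat.), glucose dehydrogenase (GDH), D-glucose (1.5 equiv), KH2PO4/K2HPO4 buffer pH 6.5, 10% DMSO, 30 °C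
Reagents that add atoms: none
Why: Ketoreductase-catalysed dynamic reductive kinetic resolution: the α-chloro-β-keto ester racemises through its enol while the enzyme reduces only the (2S) ketone on one carbonyl face, so C3 (R) and C2 (S) are set together as the syn chlorohydrin.

Step 6
Reactants: 6 ethyl (2S,3R)-3-[5-bromo-3,4-dimethoxy-2-(prop-2-en-1-yloxy)phenyl]-2-chloro-3-hydroxypropanoate
Product: 7 ethyl (2S,3R)-3-[5-bromo-3,4-dimethoxy-2-(prop-2-en-1-yloxy)phenyl]-3-{[tert-butyl(dimethyl)silyl]oxy}-2-chloropropanoate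
Conditions: TBSOTf (1.3 equiv), 2,6-lutidine (2 equiv), CH2Cl2, −78 to 0 °C
Reagents that add atoms: tert-butyldimethylsilyl triflate CC(C)(C)[Si](C)(C)OS(=O)(=O)C(F)(F)F
Why: Silyl ether formation with a hindered non-nucleophilic base blocks the C3 oxygen, so that later only the tertiary alkoxide can displace chloride, without epimerising the α-chloro ester.

Step 7
Reactants: 7 ethyl (2S,3R)-3-[5-bromo-3,4-dimethoxy-2-(prop-2-en-1-yloxy)phenyl]-3-{[tert-butyl(dimethyl)silyl]oxy}-2-chloropropanoate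
Product: 9 (3S,4R)-4-[5-bromo-3,4-dimethoxy-2-(prop-2-en-1-yloxy)phenyl]-4-{[tert-butyl(dimethyl)silyl]oxy}-3-chloro-2-methylbutan-2-ol, via methyl ketone 8 (not isolated)
Conditions: MeMgBr (3.5 equiv), CeCl3 (3.5 equiv), THF, −78 to −20 °C; aq. NH4Cl
Reagents that add atoms: methylmagnesium bromide C[Mg]Br
Why: Cerium-moderated double Grignard addition to the ester proceeds through the methyl ketone without enolising the α-chloro carbonyl intermediates, so both stereocentres are untouched.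

Step 8
Reactants: 9 (3S,4R)-4-[5-bromo-3,4-dimethoxy-2-(prop-2-en-1-yloxy)phenyl]-4-{[tert-butyl(dimethyl)silyl]oxy}-3-chloro-2-methylbutan-2-ol
Product: 10 {(R)-[5-bromo-3,4-dimethoxy-2-(prop-2-en-1-yloxy)phenyl][(2R)-3,3-dimethyloxiran-2-yl]methoxy}(tert-butyl)dimethylsilane
Conditions: KOtBu (1.2 equiv), THF, 0 °C
Reagents that add atoms: none
Why: Intramolecular Williamson etherification (chlorohydrin to epoxide): the tertiary alkoxide displaces chloride by 3-exo-tet SN2 with inversion, giving the erythro epoxy silyl ether.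

Step 9
Reactants: 10 {(R)-[5-bromo-3,4-dimethoxy-2-(prop-2-en-1-yloxy)phenyl][(2R)-3,3-dimethyloxiran-2-yl]methoxy}(tert-butyl)dimethylsilane
Product: 12 2-[(2S,3R)-5-bromo-3-{[tert-butyl(dimethyl)silyl]oxy}-6,7-dimethoxy-2,3-dihydro-1-benzofuran-2-yl]propan-2-ol, via free phenol 11 (not isolated)
Conditions: Pd(PPh3)4 (5 mol %), K2CO3 (2 equiv), MeOH, rt then 45 °C
Reagents that add atoms: none
Why: Zerovalent palladium ionises the allyl aryl ether (Tsuji–Trost deallylation, methanol as allyl acceptor) and the freed phenoxide opens the epoxide at its CH carbon by 5-exo-tet SN2, so C2 is set with inversion and lies cis to the C3 silyloxy group.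

Step 10
Reactants: 12 2-[(2S,3R)-5-bromo-3-{[tert-butyl(dimethyl)silyl]oxy}-6,7-dimethoxy-2,3-dihydro-1-benzofuran-2-yl]propan-2-ol
Product: 14 1-[(2S,3R)-3-{[tert-butyl(dimethyl)silyl]oxy}-2-(2-hydroxypropan-2-yl)-6,7-dimethoxy-2,3-dihydro-1-benzofuran-5-yl]ethan-1-one, via enol ether 13 (not isolated)
Conditions: tributyl(1-ethoxyvinyl)stannane (1.5 equiv), PdCl2(PPh3)2 (5 mol %), toluene, 100 °C; then 0.5 M HCl, THF, 0 °C
Reagents that add atoms: tributyl(1-ethoxyvinyl)stannane C=C(OCC)[Sn](CCCC)(CCCC)CCCC; water O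
Why: Stille coupling installs a masked acetyl group that brief dilute-acid hydrolysis of the enol ether unveils, and it is run here so that zerovalent palladium never meets the later allylic aryl ether.

Step 11
Reactants: 14 1-[(2S,3R)-3-{[tert-butyl(dimethyl)silyl]oxy}-2-(2-hydroxypropan-2-yl)-6,7-dimethoxy-2,3-dihydro-1-benzofuran-5-yl]ethan-1-one
Product: 15 1-[(2R,3R)-3-{[tert-butyl(dimethyl)silyl]oxy}-6,7-dimethoxy-2-(prop-1-en-2-yl)-2,3-dihydro-1-benzofuran-5-yl]ethan-1-one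
Conditions: Burgess reagent (2 equiv), toluene, 50 °C
Reagents that add atoms: none
Why: Burgess dehydration (syn-elimination of the tertiary sulfamate) takes one of six methyl hydrogens in preference to the single C2–H on the oxygen-bearing carbon, giving the isopropenyl group with both stereocentres unchanged (the C2 descriptor changes from S to R only because the priorities change).

Step 12
Reactants: 15 1-[(2R,3R)-3-{[tert-butyl(dimethyl)silyl]oxy}-6,7-dimethoxy-2-(prop-1-en-2-yl)-2,3-dihydro-1-benzofuran-5-yl]ethan-1-one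
Product: 16 1-[(2R,3R)-3-hydroxy-6,7-dimethoxy-2-(prop-1-en-2-yl)-2,3-dihydro-1-benzofuran-5-yl]ethan-1-one
Conditions: TBAF (1.2 equiv), AcOH (1.2 equiv), THF, 0 °C to rt
Reagents that add atoms: none
Why: Buffered fluoride desilylation frees the benzylic alcohol without acid, which would ionise C3 and aromatise the ring to a benzofuran.

Step 13
Reactants: 16 1-[(2R,3R)-3-hydroxy-6,7-dimethoxy-2-(prop-1-en-2-yl)-2,3-dihydro-1-benzofuran-5-yl]ethan-1-one
Product: 17 (2R,3R)-5-acetyl-6,7-dimethoxy-2-(prop-1-en-2-yl)-2,3-dihydro-1-benzofuran-3-yl (2Z)-2-methylbut-2-enoate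
Conditions: angelic acid (3 equiv), 2,4,6-trichlorobenzoyl chloride (3 equiv), Et3N (3.3 equiv), toluene, rt, 2 h; then 16, 75 °C
Reagents that add atoms: angelic acid C/C=C(/C)C(=O)O
Why: Yamaguchi-type mixed-anhydride esterification without a nucleophilic amine catalyst acylates the C3 oxygen (configuration retained) and avoids the conjugate-addition pathway that isomerises angelate (Z) to tiglate (E).

**Compound list**
1 | 1-(2-hydroxy-3,4-dimethoxyphenyl)ethan-1-one | CC(=O)c1ccc(OC)c(OC)c1O | starting material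
2 | 1-(5-bromo-2-hydroxy-3,4-dimethoxyphenyl)ethan-1-one | CC(=O)c1cc(Br)c(OC)c(OC)c1O | intermediate
3 | 1-[5-bromo-3,4-dimethoxy-2-(prop-2-en-1-yloxy)phenyl]ethan-1-one | CC(=O)c1cc(Br)c(OC)c(OC)c1OCC=C | intermediate
4 | ethyl 3-[5-bromo-3,4-dimethoxy-2-(prop-2-en-1-yloxy)phenyl]-3-oxopropanoate | CCOC(=O)CC(=O)c1cc(Br)c(OC)c(OC)c1OCC=C | intermediate
5 | ethyl 3-[5-bromo-3,4-dimethoxy-2-(prop-2-en-1-yloxy)phenyl]-2-chloro-3-oxopropanoate (racemic, configurationally labile) | CCOC(=O)C(Cl)C(=O)c1cc(Br)c(OC)c(OC)c1OCC=C | intermediate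
6 | ethyl (2S,3R)-3-[5-bromo-3,4-dimethoxy-2-(prop-2-en-1-yloxy)phenyl]-2-chloro-3-hydroxypropanoate | CCOC(=O)[C@@H](Cl)[C@H](O)c1cc(Br)c(OC)c(OC)c1OCC=C | intermediate
7 | ethyl (2S,3R)-3-[5-bromo-3,4-dimethoxy-2-(prop-2-en-1-yloxy)phenyl]-3-{[tert-butyl(dimethyl)silyl]oxy}-2-chloropropanoate | CCOC(=O)[C@@H](Cl)[C@H](O[Si](C)(C)C(C)(C)C)c1cc(Br)c(OC)c(OC)c1OCC=C | intermediate
8 | (3S,4R)-4-[5-bromo-3,4-dimethoxy-2-(prop-2-en-1-yloxy)phenyl]-4-{[tert-butyl(dimethyl)silyl]oxy}-3-chlorobutan-2-one (methyl ketone, not isolated) | CC(=O)[C@@H](Cl)[C@H](O[Si](C)(C)C(C)(C)C)c1cc(Br)c(OC)c(OC)c1OCC=C | intermediate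
9 | (3S,4R)-4-[5-bromo-3,4-dimethoxy-2-(prop-2-en-1-yloxy)phenyl]-4-{[tert-butyl(dimethyl)silyl]oxy}-3-chloro-2-methylbutan-2-ol | CC(C)(O)[C@@H](Cl)[C@H](O[Si](C)(C)C(C)(C)C)c1cc(Br)c(OC)c(OC)c1OCC=C | intermediate
10 | {(R)-[5-bromo-3,4-dimethoxy-2-(prop-2-en-1-yloxy)phenyl][(2R)-3,3-dimethyloxiran-2-yl]methoxy}(tert-butyl)dimethylsilane | CC1(C)O[C@@H]1[C@H](O[Si](C)(C)C(C)(C)C)c2cc(Br)c(OC)c(OC)c2OCC=C | intermediate
11 | 4-bromo-6-{(R)-{[tert-butyl(dimethyl)silyl]oxy}[(2R)-3,3-dimethyloxiran-2-yl]methyl}-2,3-dimethoxyphenol (free phenol, not isolated) | CC1(C)O[C@@H]1[C@H](O[Si](C)(C)C(C)(C)C)c2cc(Br)c(OC)c(OC)c2O | intermediate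
12 | 2-[(2S,3R)-5-bromo-3-{[tert-butyl(dimethyl)silyl]oxy}-6,7-dimethoxy-2,3-dihydro-1-benzofuran-2-yl]propan-2-ol | O1[C@H](C(C)(C)O)[C@H](O[Si](C)(C)C(C)(C)C)c2cc(Br)c(OC)c(OC)c12 | intermediate
13 | 2-[(2S,3R)-3-{[tert-butyl(dimethyl)silyl]oxy}-5-(1-ethoxyethenyl)-6,7-dimethoxy-2,3-dihydro-1-benzofuran-2-yl]propan-2-ol (enol ether, not isolated) | O1[C@H](C(C)(C)O)[C@H](O[Si](C)(C)C(C)(C)C)c2cc(C(=C)OCC)c(OC)c(OC)c12 | intermediate
14 | 1-[(2S,3R)-3-{[tert-butyl(dimethyl)silyl]oxy}-2-(2-hydroxypropan-2-yl)-6,7-dimethoxy-2,3-dihydro-1-benzofuran-5-yl]ethan-1-one | O1[C@H](C(C)(C)O)[C@H](O[Si](C)(C)C(C)(C)C)c2cc(C(C)=O)c(OC)c(OC)c12 | intermediate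
15 | 1-[(2R,3R)-3-{[tert-butyl(dimethyl)silyl]oxy}-6,7-dimethoxy-2-(prop-1-en-2-yl)-2,3-dihydro-1-benzofuran-5-yl]ethan-1-one | O1[C@H](C(C)=C)[C@H](O[Si](C)(C)C(C)(C)C)c2cc(C(C)=O)c(OC)c(OC)c12 | intermediate
16 | 1-[(2R,3R)-3-hydroxy-6,7-dimethoxy-2-(prop-1-en-2-yl)-2,3-dihydro-1-benzofuran-5-yl]ethan-1-one | O1[C@H](C(C)=C)[C@H](O)c2cc(C(C)=O)c(OC)c(OC)c12 | intermediate
17 | (2R,3R)-5-acetyl-6,7-dimethoxy-2-(prop-1-en-2-yl)-2,3-dihydro-1-benzofuran-3-yl (2Z)-2-methylbut-2-enoate | C=C(C)[C@H]1Oc2c(cc(C(C)=O)c(OC)c2OC)[C@H]1OC(=O)/C(C)=C\C | target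

**Totals**
Total step count: 13. Longest linear sequence: 13 steps (fully linear from 1).

**Three steps most likely to fail**

Step 5 (enzymatic dynamic reduction). The ortho-alkoxy, tetrasubstituted aryl ketone may be a poor fit for the panel enzymes, or only anti-selective enzymes may be found.

Step 11 (dehydration). Elimination toward C2 would give the enol ether and then a benzofuran. The fallback sets out from epoxide 10 and never makes the tertiary alcohol. Diethylaluminium 2,2,6,6-tetramethylpiperidide (from Et2AlCl and lithium 2,2,6,6-tetramethylpiperidide) in toluene at 0 °C isomerises the epoxide, without breaking the C2–O bond, to (1R,2S)-1-[5-bromo-3,4-dimethoxy-2-(prop-2-en-1-yloxy)phenyl]-1-{[tert-butyl(dimethyl)silyl]oxy}-3-methylbut-3-en-2-ol F1. Pd(PPh3)4/K2CO3/MeOH removes the allyl group to give 4-bromo-6-[(1R,2S)-1-{[tert-butyl(dimethyl)silyl]oxy}-2-hydroxy-3-methylbut-3-en-1-yl]-2,3-dimethoxyphenol F2. Stille coupling with tributyl(1-ethoxyvinyl)stannane/PdCl2(PPh3)2 gives 6-[(1R,2S)-1-{[tert-butyl(dimethyl)silyl]oxy}-2-hydroxy-3-methylbut-3-en-1-yl]-4-(1-ethoxyethenyl)-2,3-dimethoxyphenol F3 (not isolated), and dilute HCl converts it to 1-{5-[(1R,2S)-1-{[tert-butyl(dimethyl)silyl]oxy}-2-hydroxy-3-methylbut-3-en-1-yl]-4-hydroxy-2,3-dimethoxyphenyl}ethan-1-one F4. Intramolecular Mitsunobu etherification (PPh3, DIAD, THF, 0 °C) closes the ring with inversion at the allylic carbinol carbon and comes back to the route at 15.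

Step 13 (angeloylation). The hindered benzylic alcohol may acylate slowly, and heat can cause Z-to-E isomerisation or loss of the ester to a benzofuran. The fallback sets out from 16 and builds the Z-olefin on the substrate. Esterification with 2-[bis(2,2,2-trifluoroethoxy)phosphoryl]propanoic acid (DCC, cat. DMAP, CH2Cl2, 0 °C) gives (2R,3R)-5-acetyl-6,7-dimethoxy-2-(prop-1-en-2-yl)-2,3-dihydro-1-benzofuran-3-yl 2-[bis(2,2,2-trifluoroethoxy)phosphoryl]propanoate F5. Still–Gennari olefination (KN(SiMe3)2, 18-crown-6, THF, −78 °C, then acetaldehyde) gives the Z-trisubstituted ester and comes back to the route at 17.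

**Further compounds**
F1 | step 11 | (1R,2S)-1-[5-bromo-3,4-dimethoxy-2-(prop-2-en-1-yloxy)phenyl]-1-{[tert-butyl(dimethyl)silyl]oxy}-3-methylbut-3-en-2-ol | C=C(C)[C@H](O)[C@H](O[Si](C)(C)C(C)(C)C)c1cc(Br)c(OC)c(OC)c1OCC=C
F2 | step 11 | 4-bromo-6-[(1R,2S)-1-{[tert-butyl(dimethyl)silyl]oxy}-2-hydroxy-3-methylbut-3-en-1-yl]-2,3-dimethoxyphenol | C=C(C)[C@H](O)[C@H](O[Si](C)(C)C(C)(C)C)c1cc(Br)c(OC)c(OC)c1O
F3 | step 11 | 6-[(1R,2S)-1-{[tert-butyl(dimethyl)silyl]oxy}-2-hydroxy-3-methylbut-3-en-1-yl]-4-(1-ethoxyethenyl)-2,3-dimethoxyphenol | C=C(C)[C@H](O)[C@H](O[Si](C)(C)C(C)(C)C)c1cc(C(=C)OCC)c(OC)c(OC)c1O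
F4 | step 11 | 1-{5-[(1R,2S)-1-{[tert-butyl(dimethyl)silyl]oxy}-2-hydroxy-3-methylbut-3-en-1-yl]-4-hydroxy-2,3-dimethoxyphenyl}ethan-1-one | C=C(C)[C@H](O)[C@H](O[Si](C)(C)C(C)(C)C)c1cc(C(C)=O)c(OC)c(OC)c1O
F5 | step 13 | (2R,3R)-5-acetyl-6,7-dimethoxy-2-(prop-1-en-2-yl)-2,3-dihydro-1-benzofuran-3-yl 2-[bis(2,2,2-trifluoroethoxy)phosphoryl]propanoate (both epimers at the phosphonate carbon) | O1[C@H](C(C)=C)[C@H](OC(=O)C(C)P(=O)(OCC(F)(F)F)OCC(F)(F)F)c2cc(C(C)=O)c(OC)c(OC)c12
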